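**Retrosynthetic overview**
1. The C1 methyl group is put on last by cross-coupling of an enol triflate made from a tetracyclic α-ketol (C2 ketone next to the C25 tertiary alcohol); the eight-membered ring fixes the alkene geometry.
2. Key disconnection, C25–C2: ring C is closed when an acylsamarium (acyl anion, made from an acid chloride) adds to the C25 ketone. This forms the tertiary carbinol and the eight-membered ring in one step.
3. Ring B comes from a Robinson annulation of a ring-A β-keto ester with an α-substituted vinyl ketone that already carries ring D and C11; hydrogenation then sets C19 and C23.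
4. The vinyl ketone comes from cyclopentenone (ring D) by Cu-catalysed methyl addition and enolate alkylation with a C11-stereodefined iodide from methyl (R)-3-methylglutarate, followed by triflate carbonylation to introduce C2.
5. Ring order: D and A are bought as rings, B is formed by annulation, C is formed last in the key step.

Assumption: in the two catalyst-controlled steps (5 and 10) the ligand or catalyst antipode is the one that gives the configuration drawn.

Atom labels (target): C1 = CH3 on C2; C2=C3 alkene; ring D = C3–C4–C5–C6(CH3)–C8; chain C9–C10–C11(CH3); ring B = C13–C14–C15–C23–C24–C25(OH); ring A = C15–C17–C18–C19(iPr)–C23; C16 = CO2H. Target configuration: 6R, 8S, 11S, 13R, 15S, 19R, 23S, 25R.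

**Route**

Step 1
Reactants: 1 methyl 2-oxocyclopentane-1-carboxylate; 2 acetone
Product: 4 methyl 2-oxo-3-(propan-2-ylidene)cyclopentane-1-carboxylate, via aldol adduct 3 (not isolated)
Conditions: NaH then n-BuLi, THF, 0 °C; 2, −78 °C; AcOH; then TsOH (cat.), PhMe, 80 °C
Reagents that add atoms: none
Why: The dianion of the β-keto ester reacts at its γ-carbon (future C19) in a Weiler dianion aldol addition, and acid-catalysed dehydration gives the conjugated, achiral isopropylidene ketone (the C15–H centre is freely epimerisable).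

Step 2
Reactants: 5 (3R)-5-methoxy-3-methyl-5-oxopentanoic acid (methyl hydrogen (R)-3-methylglutarate)
Product: 7 (4S)-4-methyloxan-2-one, via hydroxy acid 6 (not isolated)
Conditions: LiBH4, THF, 0 °C → rt; then 3 M HCl, rt
Reagents that add atoms: none
Why: Borohydride reduces the ester but not the lithium carboxylate (chemoselective ester reduction) and acid then lactonises the hydroxy acid, so the former ester carbon becomes C9 and the stereocentre (future C11) is untouched, its descriptor changing only through CIP priorities.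

Step 3
Reactants: 7 (4S)-4-methyloxan-2-one
Product: 8 (3S)-5-hydroxy-N-methoxy-N,3-dimethylpentanamide
Conditions: MeO(Me)NH·HCl, i-PrMgCl, THF, −20 → 0 °C
Reagents that add atoms: N,O-dimethylhydroxylamine hydrochloride (CNOC.Cl)
Why: Weinreb aminolysis of the lactone by the chloromagnesium amide opens the ring to the hydroxy amide without touching the stereocentre.

Step 4
Reactants: 8 (3S)-5-hydroxy-N-methoxy-N,3-dimethylpentanamide
Product: 9 (3R)-5-iodo-N-methoxy-N,3-dimethylpentanamide
Conditions: I2, PPh3, imidazole, CH2Cl2, 0 °C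
Reagents that add atoms: iodine (II)
Why: Appel-type (Garegg–Samuelsson) iodination converts the primary alcohol into the iodide by SN2 displacement of the oxyphosphonium group, with the stereocentre remote from the reaction site.

Step 5
Reactants: 10 cyclopent-2-en-1-one; 9 (3R)-5-iodo-N-methoxy-N,3-dimethylpentanamide
Product: 12 (3S)-N-methoxy-N,3-dimethyl-5-[(1S,2R)-2-methyl-5-oxocyclopentyl]pentanamide, via zinc enolate 11 (not isolated)
Conditions: Me2Zn, (CuOTf)2·C6H6 (1 mol %), chiral phosphoramidite ligand (2.5 mol %), PhMe, −30 °C; then 9, HMPA, 0 °C → rt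
Reagents that add atoms: dimethylzinc (C[Zn]C)
Why: Copper-catalysed asymmetric conjugate addition sets C6 (R) under ligand control, and the regiodefined zinc enolate is alkylated by the primary iodide anti to the new methyl group (tandem conjugate addition–enolate alkylation), giving the 2,3-trans ketone with C8 (S).

Step 6
Reactants: 12 (3S)-N-methoxy-N,3-dimethyl-5-[(1S,2R)-2-methyl-5-oxocyclopentyl]pentanamide
Product: 13 (4R,5S)-5-{(3S)-5-[methoxy(methyl)amino]-3-methyl-5-oxopentyl}-4-methylcyclopent-1-en-1-yl trifluoromethanesulfonate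
Conditions: KHMDS (1.05 equiv), THF, −78 °C; PhNTf2, −78 → 0 °C
Reagents that add atoms: N-phenylbis(trifluoromethanesulfonimide) (O=S(=O)(N(c1ccccc1)S(=O)(=O)C(F)(F)F)C(F)(F)F)
Why: Kinetic deprotonation takes place at the unhindered α-CH2 (C4) rather than at the tertiary C8–H or the less acidic amide α-CH2, and O-triflation of this enolate gives the enol triflate with C8 intact.

Step 7
Reactants: 13 (4R,5S)-5-{(3S)-5-[methoxy(methyl)amino]-3-methyl-5-oxopentyl}-4-methylcyclopent-1-en-1-yl trifluoromethanesulfonate
Product: 14 benzyl (4R,5S)-5-{(3S)-5-[methoxy(methyl)amino]-3-methyl-5-oxopentyl}-4-methylcyclopent-1-ene-1-carboxylate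
Conditions: Pd(OAc)2 (5 mol %), dppf, CO (1 atm), BnOH, Et3N, DMF, 60 °C
Reagents that add atoms: carbon monoxide ([C-]#[O+]); benzyl alcohol (OCc1ccccc1)
Why: Palladium-catalysed alkoxycarbonylation of the vinyl triflate (oxidative addition, CO insertion, alcoholysis) introduces C2 at the carboxyl oxidation level as a benzyl ester.

Step 8
Reactants: 14 benzyl (4R,5S)-5-{(3S)-5-[methoxy(methyl)amino]-3-methyl-5-oxopentyl}-4-methylcyclopent-1-ene-1-carboxylate
Product: 15 benzyl (4R,5S)-4-methyl-5-[(3S)-3-methyl-5-oxohexyl]cyclopent-1-ene-1-carboxylate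
Conditions: MeMgBr (1.2 equiv), THF, −40 → −10 °C; aq. NH4Cl
Reagents that add atoms: methylmagnesium bromide (C[Mg]Br)
Why: In this Weinreb ketone synthesis the chelated tetrahedral intermediate stops at the methyl ketone (C25=O with C24), and the amide reacts faster than the conjugated benzyl ester at low temperature.

Step 9
Reactants: 15 benzyl (4R,5S)-4-methyl-5-[(3S)-3-methyl-5-oxohexyl]cyclopent-1-ene-1-carboxylate
Product: 16 benzyl (4R,5S)-4-methyl-5-[(3S)-3-methyl-4-methylidene-5-oxohexyl]cyclopent-1-ene-1-carboxylate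
Conditions: (CH2O)n, N-methylanilinium trifluoroacetate, THF, reflux
Reagents that add atoms: formaldehyde as paraformaldehyde (C=O)
Why: Gras α-methylenation (Mannich condensation through the more substituted enol, then amine elimination) installs C14 on the methylene carbon C13 of the methyl ketone and gives the α-substituted vinyl ketone.

Step 10
Reactants: 4 methyl 2-oxo-3-(propan-2-ylidene)cyclopentane-1-carboxylate; 16 benzyl (4R,5S)-4-methyl-5-[(3S)-3-methyl-4-methylidene-5-oxohexyl]cyclopent-1-ene-1-carboxylate
Product: 18 methyl (7aS)-6-{(2S)-4-[(1S,5R)-2-(benzyloxycarbonyl)-5-methylcyclopent-2-en-1-yl]butan-2-yl}-5-oxo-3-(propan-2-ylidene)-2,3,5,6,7,7a-hexahydro-1H-indene-7a-carboxylate, via Michael adduct 17 (not isolated)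
Conditions: cinchona-alkaloid squaramide (10 mol %), PhMe, −20 °C → rt; then TsOH·H2O, reflux (Dean–Stark)
Reagents that add atoms: none
Why: This is a Robinson annulation in which the bifunctional catalyst holds the β-keto ester enolate and the enone by hydrogen bonding so that the Michael addition creates the quaternary C15 (S) under catalyst control, and the acid-catalysed aldol condensation of the C24 methyl group onto the C23 ketone then closes ring B as a planar dienone (C13 stays epimerisable).

Step 11
Reactants: 18 methyl (7aS)-6-{(2S)-4-[(1S,5R)-2-(benzyloxycarbonyl)-5-methylcyclopent-2-en-1-yl]butan-2-yl}-5-oxo-3-(propan-2-ylidene)-2,3,5,6,7,7a-hexahydro-1H-indene-7a-carboxylate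
Product: 20 methyl (3R,3aS,6R,7aS)-6-{(2S)-4-[(1S,5R)-2-carboxy-5-methylcyclopentyl]butan-2-yl}-5-oxo-3-(propan-2-yl)octahydro-1H-indene-7a-carboxylate (keto acid; epimers at the carboxyl-bearing C3), via C13-epimer mixture 19 (not isolated)
Conditions: H2 (4 atm), 10% Pd/C, EtOAc, rt; filter; K2CO3, MeOH, rt; then 1 M HCl
Reagents that add atoms: none
Why: Heterogeneous hydrogenation delivers hydrogen to C19 and C23 of the s-cis diene unit from the face opposite the axial angular ester, giving the trans-hydrindanone with the isopropyl group cis to the ester (19R, 23S), while the same operation saturates the ring-D enoate and hydrogenolyses the benzyl ester, and base equilibration places the C13 side chain equatorial (13R).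

Step 12
Reactants: 20 methyl (3R,3aS,6R,7aS)-6-{(2S)-4-[(1S,5R)-2-carboxy-5-methylcyclopentyl]butan-2-yl}-5-oxo-3-(propan-2-yl)octahydro-1H-indene-7a-carboxylate
Product: 22 methyl 1-nor-2-oxo-2,3-dihydrosesterfisherate (tetracyclic α-ketol; C2 ketone; 25R tertiary alcohol; C3 epimers), via acid chloride 21 (not isolated)
Conditions: (COCl)2, DMF (cat.), CH2Cl2, 0 °C → rt, evaporate; then slow addition to SmI2 (2.5 equiv), THF, −40 °C → rt (5 mM); 0.1 M HCl
Reagents that add atoms: none
Why: Proposed new method: SmI2 reduces the acid chloride (far faster than the unactivated ketone in HMPA-free THF) by two single-electron transfers to an acylsamarium(III), a true acyl anion, which adds to the C25 ketone through the equatorial C13 tether along the equatorial trajectory, closing the eight-membered ring with the new C25–C2 bond equatorial and the O–Sm axial (25R, trans-fused 6/8 junction); the closest known reactions are the intermolecular SmI2-mediated coupling of acid chlorides with ketones to α-ketols and SmI2-promoted eight-membered carbocyclisations.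

Step 13
Reactants: 22 methyl 1-nor-2-oxo-2,3-dihydrosesterfisherate
Product: 23 methyl 1-nor-2-(trifluoromethylsulfonyloxy)sesterfisherate (C2=C3 enol triflate of 22)
Conditions: KHMDS (2.3 equiv), THF, −78 °C; PhNTf2, −78 → −20 °C
Reagents that add atoms: N-phenylbis(trifluoromethanesulfonimide) (O=S(=O)(N(c1ccccc1)S(=O)(=O)C(F)(F)F)C(F)(F)F)
Why: After deprotonation of the hydroxyl group the ketone can enolise only towards C3 (C25 is quaternary), and O-triflation of this enolate gives the tetrasubstituted enol triflate whose geometry is fixed by the eight-membered ring, which also erases the C3 epimers.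

Step 14
Reactants: 23 methyl 1-nor-2-(trifluoromethylsulfonyloxy)sesterfisherate
Product: 24 methyl sesterfisherate (methyl ester of 25)
Conditions: MeZnCl (4 equiv), Pd(PPh3)4 (10 mol %), THF, 60 °C
Reagents that add atoms: methylzinc chloride (C[Zn]Cl)
Why: Negishi cross-coupling (oxidative addition, transmetalation, reductive elimination with retention of alkene geometry) replaces the triflate by the C1 methyl group and completes the tetrasubstituted C2=C3 alkene.

Step 15
Reactants: 24 methyl sesterfisherate
Product: 25 sesterfisheric acid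
Conditions: n-PrSLi, HMPA, rt; then 1 M HCl
Reagents that add atoms: none
Why: SN2 demethylation of the hindered angular methyl ester by thiolate at the methyl carbon avoids attack at the shielded carbonyl and leaves the tertiary allylic alcohol and all stereocentres untouched.

**Compound list**

1 | methyl 2-oxocyclopentane-1-carboxylate | COC(=O)C1CCCC1=O | starting material
2 | acetone | CC(C)=O | starting material
3 | methyl 3-(2-hydroxypropan-2-yl)-2-oxocyclopentane-1-carboxylate (aldol adduct) | COC(=O)C1CCC(C(C)(C)O)C1=O | intermediate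
4 | methyl 2-oxo-3-(propan-2-ylidene)cyclopentane-1-carboxylate | COC(=O)C1CCC(=C(C)C)C1=O | intermediate
5 | (3R)-5-methoxy-3-methyl-5-oxopentanoic acid | COC(=O)C[C@H](C)CC(=O)O | starting material
6 | (3S)-5-hydroxy-3-methylpentanoic acid | OCC[C@H](C)CC(=O)O | intermediate
7 | (4S)-4-methyloxan-2-one | O=C1C[C@@H](C)CCO1 | intermediate
8 | (3S)-5-hydroxy-N-methoxy-N,3-dimethylpentanamide | OCC[C@H](C)CC(=O)N(C)OC | intermediate
9 | (3R)-5-iodo-N-methoxy-N,3-dimethylpentanamide | ICC[C@H](C)CC(=O)N(C)OC | intermediate
10 | cyclopent-2-en-1-one | O=C1C=CCC1 | starting material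
11 | methylzinc (3R)-3-methylcyclopent-1-en-1-olate | C[Zn]OC1=C[C@H](C)CC1 | intermediate
12 | (3S)-N-methoxy-N,3-dimethyl-5-[(1S,2R)-2-methyl-5-oxocyclopentyl]pentanamide | O=C1CC[C@@H](C)[C@@H]1CC[C@H](C)CC(=O)N(C)OC | intermediate
13 | (4R,5S)-5-{(3S)-5-[methoxy(methyl)amino]-3-methyl-5-oxopentyl}-4-methylcyclopent-1-en-1-yl trifluoromethanesulfonate | O=S(=O)(OC1=CC[C@@H](C)[C@@H]1CC[C@H](C)CC(=O)N(C)OC)C(F)(F)F | intermediate
14 | benzyl (4R,5S)-5-{(3S)-5-[methoxy(methyl)amino]-3-methyl-5-oxopentyl}-4-methylcyclopent-1-ene-1-carboxylate | O=C(OCc1ccccc1)C1=CC[C@@H](C)[C@@H]1CC[C@H](C)CC(=O)N(C)OC | intermediate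
15 | benzyl (4R,5S)-4-methyl-5-[(3S)-3-methyl-5-oxohexyl]cyclopent-1-ene-1-carboxylate | O=C(OCc1ccccc1)C1=CC[C@@H](C)[C@@H]1CC[C@H](C)CC(C)=O | intermediate
16 | benzyl (4R,5S)-4-methyl-5-[(3S)-3-methyl-4-methylidene-5-oxohexyl]cyclopent-1-ene-1-carboxylate | O=C(OCc1ccccc1)C1=CC[C@@H](C)[C@@H]1CC[C@H](C)C(=C)C(C)=O | intermediate
17 | methyl (1S)-1-{(3S)-2-acetyl-5-[(1S,5R)-2-(benzyloxycarbonyl)-5-methylcyclopent-2-en-1-yl]-3-methylpentyl}-2-oxo-3-(propan-2-ylidene)cyclopentane-1-carboxylate (Michael adduct; C13 epimers) | O=C(OCc1ccccc1)C1=CC[C@@H](C)[C@@H]1CC[C@H](C)C(C(C)=O)C[C@@]1(C(=O)OC)CCC(=C(C)C)C1=O | intermediate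
18 | methyl (7aS)-6-{(2S)-4-[(1S,5R)-2-(benzyloxycarbonyl)-5-methylcyclopent-2-en-1-yl]butan-2-yl}-5-oxo-3-(propan-2-ylidene)-2,3,5,6,7,7a-hexahydro-1H-indene-7a-carboxylate (dienone; C13 epimers) | O=C(OCc1ccccc1)C1=CC[C@@H](C)[C@@H]1CC[C@H](C)C1C[C@@]2(C(=O)OC)CCC(=C(C)C)C2=CC1=O | intermediate
19 | C13-epimer mixture of 20 (crude hydrogenation product) | OC(=O)C1CC[C@@H](C)[C@@H]1CC[C@H](C)C1C[C@@]2(C(=O)OC)CC[C@H](C(C)C)[C@@H]2CC1=O | intermediate
20 | methyl (3R,3aS,6R,7aS)-6-{(2S)-4-[(1S,5R)-2-carboxy-5-methylcyclopentyl]butan-2-yl}-5-oxo-3-(propan-2-yl)octahydro-1H-indene-7a-carboxylate (epimers at the carboxyl-bearing C3) | OC(=O)C1CC[C@@H](C)[C@@H]1CC[C@H](C)[C@H]1C[C@@]2(C(=O)OC)CC[C@H](C(C)C)[C@@H]2CC1=O | intermediate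
21 | acid chloride of 20 | O=C(Cl)C1CC[C@@H](C)[C@@H]1CC[C@H](C)[C@H]1C[C@@]2(C(=O)OC)CC[C@H](C(C)C)[C@@H]2CC1=O | intermediate
22 | methyl 1-nor-2-oxo-2,3-dihydrosesterfisherate: tetracyclic α-ketol with C2 ketone and C25 tertiary alcohol (6R,8S,11S,13R,15S,19R,23S,25R; C3 epimers) | O=C1C2CC[C@@H](C)[C@@H]2CC[C@H](C)[C@H]2C[C@@]3(C(=O)OC)CC[C@H](C(C)C)[C@@H]3C[C@]12O | intermediate
23 | methyl 1-nor-2-(trifluoromethylsulfonyloxy)sesterfisherate (ring-fixed C2=C3 enol triflate; other centres as in 25) | O=S(=O)(O/C1=C2\CC[C@@H](C)[C@@H]2CC[C@H](C)[C@H]2C[C@@]3(C(=O)OC)CC[C@H](C(C)C)[C@@H]3C[C@]12O)C(F)(F)F | intermediate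
24 | methyl sesterfisherate (methyl ester of 25) | C/C1=C2\CC[C@@H](C)[C@@H]2CC[C@H](C)[C@H]2C[C@@]3(C(=O)OC)CC[C@H](C(C)C)[C@@H]3C[C@]12O | intermediate
25 | sesterfisheric acid | C/C1=C2\CC[C@@H](C)[C@@H]2CC[C@H](C)[C@H]2C[C@@]3(C(=O)O)CC[C@H](C(C)C)[C@@H]3C[C@]12O | target

**Step count and risks**

Total step count: 15. Longest linear sequence: 14 steps (5 → 25, steps 2–15).

The three steps most likely to fail:

Step 12 (ring closure by the acylsamarium). The risks are the yield of an eight-membered ring closure against acyl dimerisation or reduction, and the configuration at C25, which rests on a conformational argument and could come out as the cis-fused epimer. The fallback sets out from 20 and comes back at 22. Couple 20 with ethanethiol (EDC, DMAP) to the S-ethyl thioester F1, and reduce this with Et3SiH and Pd/C (Fukuyama reduction) to the keto aldehyde F2. Close the ring by a ketyl (pinacol) coupling of the aldehyde with the C25 ketone (SmI2, HMPA, t-BuOH, THF, high dilution) to the C2,C25-diol F3, and oxidise its secondary hydroxyl group with Dess–Martin periodinane to 22.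

Step 11 (facial selectivity of the hydrogenation). Hydrindenones often hydrogenate to the cis-fused product, and a cis ring fusion or the C19 epimer would be the wrong outcome. The fallback sets out from 18 and comes back at 20. Reduce 18 with lithium in NH3/THF at −78 °C and quench with NH4Cl. This gives 1,6-reduction of the dienone with kinetic α-protonation, together with reductive loss of the benzyl group and saturation of the enoate, and leads to the β,γ-unsaturated keto acid F4 with a tetrasubstituted C19=C23 double bond. Hydrogenation of this isolated alkene (H2, PtO2, EtOAc) is a syn addition from the face opposite the adjacent angular ester and sets C19 and C23 together, giving 19; K2CO3/MeOH equilibration then gives 20.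

Step 10 (Michael addition of the cross-conjugated β-keto ester to a hindered α-substituted vinyl ketone). The risks are the rate and the enantioselectivity at C15. The fallback sets out from 14 and comes back at 17. Reduce the Weinreb amide 14 with Cp2Zr(H)Cl to the aldehyde F5 and methylenate it (aq. HCHO, pyrrolidine, propionic acid) to the α-substituted acrolein F6. Run the catalytic asymmetric Michael addition of 4 on this far more electrophilic enal to obtain the aldehyde adduct F7, add MeMgBr at −78 °C to give the secondary alcohol F8, and oxidise it with Dess–Martin periodinane to 17, which is cyclised with TsOH to 18 as before.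

**Further compounds**

F1 | step 12 | S-ethyl thioester of keto acid 20 | CCSC(=O)C1CC[C@@H](C)[C@@H]1CC[C@H](C)[C@H]1C[C@@]2(C(=O)OC)CC[C@H](C(C)C)[C@@H]2CC1=O
F2 | step 12 | keto aldehyde (CHO in place of the CO2H of 20) | O=CC1CC[C@@H](C)[C@@H]1CC[C@H](C)[C@H]1C[C@@]2(C(=O)OC)CC[C@H](C(C)C)[C@@H]2CC1=O
F3 | step 12 | C2,C25-diol (2-hydroxy analogue of 22; C2 and C3 epimers) | OC1C2CC[C@@H](C)[C@@H]2CC[C@H](C)[C@H]2C[C@@]3(C(=O)OC)CC[C@H](C(C)C)[C@@H]3C[C@]12O
F4 | step 11 | β,γ-unsaturated keto acid with tetrasubstituted C19=C23 alkene (15S; ring-D acid saturated) | OC(=O)C1CC[C@@H](C)[C@@H]1CC[C@H](C)C1C[C@@]2(C(=O)OC)CCC(C(C)C)=C2CC1=O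
F5 | step 10 | benzyl (4R,5S)-4-methyl-5-[(3S)-3-methyl-5-oxopentyl]cyclopent-1-ene-1-carboxylate | O=C(OCc1ccccc1)C1=CC[C@@H](C)[C@@H]1CC[C@H](C)CC=O
F6 | step 10 | benzyl (4R,5S)-5-[(3S)-4-formyl-3-methylpent-4-en-1-yl]-4-methylcyclopent-1-ene-1-carboxylate | O=C(OCc1ccccc1)C1=CC[C@@H](C)[C@@H]1CC[C@H](C)C(=C)C=O
F7 | step 10 | methyl (1S)-1-{(3S)-5-[(1S,5R)-2-(benzyloxycarbonyl)-5-methylcyclopent-2-en-1-yl]-2-formyl-3-methylpentyl}-2-oxo-3-(propan-2-ylidene)cyclopentane-1-carboxylate | O=C(OCc1ccccc1)C1=CC[C@@H](C)[C@@H]1CC[C@H](C)C(C=O)C[C@@]1(C(=O)OC)CCC(=C(C)C)C1=O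
F8 | step 10 | 1-hydroxyethyl analogue of 17 (CH(OH)CH3 in place of the acetyl group) | O=C(OCc1ccccc1)C1=CC[C@@H](C)[C@@H]1CC[C@H](C)C(C(C)O)C[C@@]1(C(=O)OC)CCC(=C(C)C)C1=O
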